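**Plan**
- Retrosynthetic cuts: C12–C13 (butenolide joined by sp3–sp2 coupling), C9–C11 (vinyl addition to a C9 ketone), C3–C4 (ring A, radical closure), then C10–C1 and C10–CH3 (enolate alkylations), which leaves (R)-carvone as ring B.
- Enabling feature: C4 of ring A is a gem-dimethyl carbon bonded to C5 of ring B and to the carbinol carbon C3. An isopropenyl group on C5 is C4 lacking one hydrogen, so hydrogen-atom transfer makes the C4 radical six atoms away from a C3 aldehyde tethered through C1–C2 to C10.
- Forward order: ring B comes from carvone (methyl, allyl, enone reduction), the allyl group becomes the C1–C3 aldehyde, ring A closes in step 6, then C11–C12 and the butenolide are attached.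
- Stereochemistry: C5 from (R)-carvone; C10 by allylation anti to isopropenyl; C8 by base equilibration (final in the rigid decalin); C3 by the chair closure; C9 by equatorial, β-face vinyl addition.

Key step: step 6

Remark: positions carry labdane numbers (ring A C1–C5/C10, ring B C5–C10, side chain C11–C16); 4 (at carvone C6) and 9, 11, 12 (at C8) are carried with their minor epimer, drawn as the major one, because both centres are re-set downstream.

**Step 1**
Reactants: 1 (R)-(−)-carvone; 2 iodomethane
Product: 4 (5R,6S)-6-methylcarvone, via carvone lithium dienolate 3 (not isolated)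
Conditions: LiN(i-Pr)2 (LDA), THF, −78 °C; then MeI, −78 to 0 °C
Reagents that add atoms: iodomethane (2), CI
Why: kinetic α′-deprotonation gives the cross-conjugated dienolate and SN2 enolate alkylation should place one methyl on carvone C6 (future C10), mainly trans to isopropenyl; the new centre need not be controlled because step 2 planarises it again.

**Step 2**
Reactants: 4 (5R,6S)-6-methylcarvone; 5 allyl bromide
Product: 7 (5S,6S)-6-allyl-6-methylcarvone, via lithium enolate 6 (not isolated)
Conditions: LiN(i-Pr)2 (LDA), THF, −78 °C; then allyl bromide, DMPU, −78 to −20 °C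
Reagents that add atoms: allyl bromide (5), C=CCBr
Why: enolate alkylation of the fully substituted α′-enolate with a reactive allylic halide, the electrophile entering on the face opposite the neighbouring isopropenyl group, so the quaternary centre (future C10) should form with allyl trans and methyl cis to isopropenyl.

**Step 3**
Reactants: 7 (5S,6S)-6-allyl-6-methylcarvone
Product: 9 (2S,3S,6R)-2-allyl-2,6-dimethyl-3-(prop-1-en-2-yl)cyclohexan-1-one, via lithium enolate 8 (not isolated)
Conditions: LiBH(s-Bu)3 (L-Selectride), THF, −78 °C; MeOH quench; then NaOMe (cat.), MeOH, rt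
Reagents that add atoms: none
Why: conjugate (1,4) hydride reduction of the β-unsubstituted enone, whose carbonyl is screened against 1,2-attack by the α-quaternary carbon and whose isolated alkenes are inert, followed by base epimerisation that should enrich the equatorial C8 methyl epimer (only moderately in this flexible ring, hence the final equilibration in step 6).

**Step 4**
Reactants: 9 (2S,3S,6R)-2-allyl-2,6-dimethyl-3-(prop-1-en-2-yl)cyclohexan-1-one
Product: 11 (2S,3S,6R)-2-(3-hydroxypropyl)-2,6-dimethyl-3-(prop-1-en-2-yl)cyclohexan-1-one, via alkyl(disiamyl)borane 10 (not isolated)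
Conditions: disiamylborane (from BH3·THF and 2-methylbut-2-ene), THF, 0 °C; then NaOH, H2O2, 0 °C to rt
Reagents that add atoms: hydrogen peroxide, OO
Why: Brown hydroboration–oxidation with a bulky dialkylborane, which should add to the monosubstituted allyl alkene much faster than to the hindered 1,1-disubstituted isopropenyl group or the doubly α-branched ketone, placing the hydroxyl on the terminal carbon (future C3).

**Step 5**
Reactants: 11 (2S,3S,6R)-2-(3-hydroxypropyl)-2,6-dimethyl-3-(prop-1-en-2-yl)cyclohexan-1-one
Product: 12 (2S,3S,6R)-2,6-dimethyl-2-(3-oxopropyl)-3-(prop-1-en-2-yl)cyclohexan-1-one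
Conditions: Dess–Martin periodinane, CH2Cl2, 0 °C to rt
Reagents that add atoms: none
Why: Dess–Martin oxidation should stop at the aldehyde under neutral conditions that leave the isopropenyl group and the ketone untouched.

**Step 6**
Reactants: 12 (2S,3S,6R)-2,6-dimethyl-2-(3-oxopropyl)-3-(prop-1-en-2-yl)cyclohexan-1-one
Product: 14 3β-hydroxy-4,4,8α,10-tetramethyl-trans-decalin-9-one, via 8β-methyl epimer 13 (not isolated)
Conditions: Fe(acac)3 (30 mol %), PhSiH3 (2.5 equiv), EtOH, 60 °C; silica filtration; then NaOMe (cat.), MeOH, rt
Reagents that add atoms: none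
Why: Fe(acac)3 and PhSiH3 in ethanol form an iron hydride that passes a hydrogen atom to the CH2 terminus of the isopropenyl group, which creates the second C4 methyl and the tertiary C4 radical; this radical adds to the carbon of the tethered C3 aldehyde, and the alkoxy radical is reduced by divalent iron and protonated by ethanol. The closest known reaction type is the iron-hydride (Mukaiyama-type) HAT-initiated reductive alkene–carbonyl radical coupling, established for alkene-tethered ketones and for alkene–aldehyde additions. Ring A closes 6-exo-trig through a chair in which the tether on C10 and the radical carbon on C5 are both equatorial on ring B, so only the trans-decalin can form. C3, the one new stereocentre, should be set by the chair that holds the aldehyde oxygen pseudo-equatorial, giving the 3β (equatorial) alcohol. The step needs chemoselective HAT and a closure that outruns reduction of the tertiary radical and β-scission of the alkoxy radical: the isopropenyl group is the only alkene, the C9 ketone could be reached only through a four-membered transition state, and the protic iron medium should capture the alkoxy radical quickly. The closing methoxide treatment equilibrates C8 in the now rigid decalin, where a β-methyl would be syn-diaxial to the C10 methyl, so that material cyclised as the 8-epimer 13 converges on 14.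

**Step 7**
Reactants: 14 3β-hydroxy-4,4,8α,10-tetramethyl-trans-decalin-9-one; 15 vinylmagnesium bromide
Product: 16 9β-vinyl-4,4,8α,10-tetramethyl-trans-decalin-3β,9α-diol
Conditions: CeCl3 (anhydrous), CH2=CHMgBr (4 equiv), THF, −78 to 0 °C; aqueous NH4Cl
Reagents that add atoms: vinylmagnesium bromide (15), C=C[Mg]Br
Why: organocerium 1,2-addition (Imamoto conditions) suppresses enolisation of the hindered ketone, and the vinyl group should enter along the equatorial β-face trajectory because the axial α-face approach to C9 meets the three syn-axial hydrogens on C1, C5 and C7, which puts C11 equatorial and the hydroxyl axial (9α); the C3 alkoxide formed first is a spectator.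

**Step 8**
Reactants: 16 9β-vinyl-4,4,8α,10-tetramethyl-trans-decalin-3β,9α-diol; 17 acetic anhydride
Product: 18 3β-acetoxy-9β-vinyl-4,4,8α,10-tetramethyl-trans-decalin-9α-ol
Conditions: Ac2O, pyridine, DMAP (cat.), CH2Cl2, rt
Reagents that add atoms: acetic anhydride (17), CC(=O)OC(C)=O
Why: DMAP-catalysed acylation should esterify only the equatorial secondary C3 alcohol, since the axial tertiary C9 alcohol between two branched carbons is too hindered to react.

**Step 9**
Reactants: 18 3β-acetoxy-9β-vinyl-4,4,8α,10-tetramethyl-trans-decalin-9α-ol; 19 3-bromofuran-2(5H)-one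
Product: 21 3β-acetoxy-9α-hydroxylabd-13-en-16,15-olide (target), via B-alkyl-9-BBN borane 20 (not isolated)
Conditions: 9-BBN (2.2 equiv), THF, 0 °C to rt; then 19, Pd(dppf)Cl2 (5 mol %), AsPh3, Cs2CO3, DMF/H2O, rt
Reagents that add atoms: 3-bromofuran-2(5H)-one (19), O=C1OCC=C1Br
Why: anti-Markovnikov hydroboration of the only alkene puts boron on C12, and the B-alkyl Suzuki–Miyaura coupling (oxidative addition of zerovalent palladium into the C–Br bond of 19, base-assisted alkyl transfer, reductive elimination) should join C12 to the butenolide α-carbon C13 under room-temperature carbonate conditions that the hindered acetate and the lactone tolerate; no stereocentre is touched.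

**Compound list**
1 | (R)-(−)-carvone | CC1=CC[C@H](CC1=O)C(C)=C | starting material
2 | iodomethane | CI | starting material
3 | lithium dienolate of carvone (α′-enolate, not isolated) | [Li]OC1=C[C@@H](CC=C1C)C(C)=C | intermediate
4 | (5R,6S)-6-methylcarvone, i.e. trans-2,6-dimethyl-5-(prop-1-en-2-yl)cyclohex-2-en-1-one (minor cis epimer carried along) | C[C@H]1[C@@H](CC=C(C)C1=O)C(C)=C | intermediate
5 | allyl bromide | C=CCBr | starting material
6 | lithium enolate of 4 (not isolated) | [Li]OC1=C(C)[C@@H](CC=C1C)C(C)=C | intermediate
7 | (5S,6S)-6-allyl-2,6-dimethyl-5-(prop-1-en-2-yl)cyclohex-2-en-1-one (allyl trans, methyl cis to isopropenyl) | C=CC[C@@]1(C)[C@@H](CC=C(C)C1=O)C(C)=C | intermediate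
8 | lithium enolate from conjugate reduction of 7 (not isolated) | C=CC[C@@]1(C)[C@@H](CCC(C)=C1O[Li])C(C)=C | intermediate
9 | (2S,3S,6R)-2-allyl-2,6-dimethyl-3-(prop-1-en-2-yl)cyclohexan-1-one (major C8 epimer drawn) | C=CC[C@@]1(C)[C@@H](CC[C@@H](C)C1=O)C(C)=C | intermediate
10 | bis(3-methylbutan-2-yl)borane adduct of 9 at the allyl terminus (not isolated) | CC(C)C(C)B(CCC[C@@]1(C)[C@@H](CC[C@@H](C)C1=O)C(C)=C)C(C)C(C)C | intermediate
11 | (2S,3S,6R)-2-(3-hydroxypropyl)-2,6-dimethyl-3-(prop-1-en-2-yl)cyclohexan-1-one | OCCC[C@@]1(C)[C@@H](CC[C@@H](C)C1=O)C(C)=C | intermediate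
12 | (2S,3S,6R)-2,6-dimethyl-2-(3-oxopropyl)-3-(prop-1-en-2-yl)cyclohexan-1-one (keto aldehyde, key-step precursor) | O=CCC[C@@]1(C)[C@@H](CC[C@@H](C)C1=O)C(C)=C | intermediate
13 | 3β-hydroxy-4,4,8β,10-tetramethyl-trans-decalin-9-one (8-epimer, from the minor epimer of 12, not isolated) | O[C@H]1CC[C@@]2(C)[C@@H](CC[C@H](C)C2=O)C1(C)C | intermediate
14 | 3β-hydroxy-4,4,8α,10-tetramethyl-trans-decalin-9-one (5α-H, 10β-CH3; key-step product) | O[C@H]1CC[C@@]2(C)[C@@H](CC[C@@H](C)C2=O)C1(C)C | intermediate
15 | vinylmagnesium bromide | C=C[Mg]Br | starting material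
16 | 9β-vinyl-4,4,8α,10-tetramethyl-trans-decalin-3β,9α-diol | O[C@H]1CC[C@@]2(C)[C@@H](CC[C@@H](C)[C@]2(O)C=C)C1(C)C | intermediate
17 | acetic anhydride | CC(=O)OC(C)=O | starting material
18 | 3β-acetoxy-9β-vinyl-4,4,8α,10-tetramethyl-trans-decalin-9α-ol | CC(=O)O[C@H]1CC[C@@]2(C)[C@@H](CC[C@@H](C)[C@]2(O)C=C)C1(C)C | intermediate
19 | 3-bromofuran-2(5H)-one | O=C1OCC=C1Br | starting material
20 | B-alkyl-9-BBN adduct of 18 with boron on C12 (not isolated) | CC(=O)O[C@H]1CC[C@@]2(C)[C@@H](CC[C@@H](C)[C@]2(O)CCB2C3CCCC2CCC3)C1(C)C | intermediate
21 | 3β-acetoxy-9α-hydroxylabd-13-en-16,15-olide (CNP0117645.1) | CC(=O)O[C@H]1CC[C@@]2(C)[C@@H](CC[C@@H](C)[C@]2(O)CCC2=CCOC2=O)C1(C)C | target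

**Count**
Total steps: 9. Longest linear sequence: 9 steps, from 1 to 21.

**Steps most likely to fail**

Step 6. The alkoxy radical next to the quaternary C4 may fragment back (β-scission) faster than it is reduced, so that the tertiary radical is merely hydrogenated; the closure may also give the 3α-alcohol. The fallback sets out from 12 and comes back at 14. Aqueous ammonia and iodine in THF should convert the aldehyde into the keto nitrile F1. The same iron-hydride HAT conditions should then close ring A onto the nitrile, a documented radical acceptor whose iminyl radical does not readily fragment, giving the cyclic imine F2, which acidic work-up hydrolyses to the 3,9-diketone F3. NaBH4 in MeOH at −20 °C should reduce only the less hindered C3 ketone, from the axial direction, to the 3β-alcohol, and methoxide equilibration of C8 returns 14. The same oxidation to F3 and borohydride reduction would also correct a 3α-alcohol.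

Step 7. The hindered ketone may be enolised instead of attacked, or the vinyl group may enter from the α-face and give the C9 epimer. The fallback sets out from 14 and comes back at 16, and it reverses the roles of the faces: oxygen, not carbon, is delivered from the α-side. Wittig methylenation (Ph3P=CH2 from Ph3PCH3Br and KOt-Bu, toluene, 90 °C) should give the 9(11)-exocyclic alkene F4. mCPBA should epoxidise it anti to the C10 methyl to give the 9α,11-epoxide F5. Excess dimethylsulfonium methylide (trimethylsulfonium iodide, n-BuLi, THF) should open the epoxide at C11 and eliminate dimethyl sulfide, the known one-carbon homologation of epoxides to allylic alcohols, which gives 16.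

Step 9. The alkylborane, flanked by a free tertiary hydroxyl, may transmetallate slowly, so that protodeboronation, β-hydride elimination, base-induced opening of the bromobutenolide or loss of the acetate take over. The fallback sets out from 18 and comes back at 21. Hydroboration with 9-BBN and oxidation with NaBO3 should give the 9α,12-diol F6. One equivalent of Dess–Martin periodinane should give the hydroxy aldehyde F7, present largely as its five-membered lactol. Wittig olefination with 3-(triphenylphosphoranylidene)dihydrofuran-2(3H)-one in toluene at 90 °C should give the (E)-α-alkylidene lactone F8. RhCl3·3H2O in EtOH at 70 °C should move the exocyclic double bond into the ring and give 21.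

**Further compounds**
F1 | step 6 | 3-[(1S,2R,6S)-type ring as in 12]propanenitrile, i.e. 12 with C≡N in place of CHO | N#CCC[C@@]1(C)[C@@H](CC[C@@H](C)C1=O)C(C)=C
F2 | step 6 | 3-imino-4,4,8α,10-tetramethyl-trans-decalin-9-one (not isolated) | N=C1CC[C@@]2(C)[C@@H](CC[C@@H](C)C2=O)C1(C)C
F3 | step 6 | 4,4,8α,10-tetramethyl-trans-decalin-3,9-dione | O=C1CC[C@@]2(C)[C@@H](CC[C@@H](C)C2=O)C1(C)C
F4 | step 7 | 9-methylene-4,4,8α,10-tetramethyl-trans-decalin-3β-ol | O[C@H]1CC[C@@]2(C)[C@@H](CC[C@@H](C)C2=C)C1(C)C
F5 | step 7 | 9α,11-epoxide of F4 (spiro-oxirane, oxygen α, CH2 β) | O[C@H]1CC[C@@]2(C)[C@@H](CC[C@@H](C)[C@]2(O3)C3)C1(C)C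
F6 | step 9 | 3β-acetoxy-9β-(2-hydroxyethyl)-4,4,8α,10-tetramethyl-trans-decalin-9α-ol | CC(=O)O[C@H]1CC[C@@]2(C)[C@@H](CC[C@@H](C)[C@]2(O)CCO)C1(C)C
F7 | step 9 | 2-(3β-acetoxy-9α-hydroxy-4,4,8α,10-tetramethyl-trans-decalin-9β-yl)acetaldehyde (open form of the lactol) | CC(=O)O[C@H]1CC[C@@]2(C)[C@@H](CC[C@@H](C)[C@]2(O)CC=O)C1(C)C
F8 | step 9 | (E)-3β-acetoxy-9α-hydroxylabd-12-en-16,15-olide (α-alkylidene lactone) | CC(=O)O[C@H]1CC[C@@]2(C)[C@@H](CC[C@@H](C)[C@]2(O)C/C=C2\CCOC2=O)C1(C)C
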